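All constants come from no measurement; the flask was simulated.

**The constants.** The constants below describe a flask in which X meets L by two routes, one giving X.L with one L and one giving Z with two, while L also decays by itself and X pairs with itself.

    X + L → X.L (k1 = 0.91 M⁻¹ s⁻¹)
    X + 2 L → Z (k2 = 15 M⁻² s⁻¹)
    L → J (k3 = 1.0 × 10⁻⁴ s⁻¹)
    L → D (k4 = 0.059 s⁻¹)
    2 X → X2 (k5 = 0.44 M⁻¹ s⁻¹)

all flasks: X 20 mM; time 10 s

| run | L |
|---|---|
| Thursday's | 25.0 mM |
| Monday's | 50.0 mM |
| Wednesday's | 100 mM |
| Saturday's | 200 mM |
| Tuesday's | 400 mM |

- amount of X.L at the end, in percent of the X charged for Thursday's, Monday's, Wednesday's, Saturday's, Tuesday's, in this order
- how that number moves from the first to the last of them (hardly changes / rises, then falls / falls all the way / rises all the way / falls, then rises)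

- percentages count the X that a species holds: one X2 counts as two
- where a step has two of a species, its rate is k times that concentration squared, and two are used at each turn
- "hardly changes" means that all values lie within two and a half points (for a concentration: within two and a half percent of the largest)
- run time (Thursday's): 10 s

**Two routes.** For each X, the route to X.L runs at 0.91 M⁻¹ s⁻¹ times L, and the route to Z at 15 M⁻² s⁻¹ times L squared. Z made per X.L made at any moment is therefore L at that moment divided by the quotient of these constants, 60.7 mM. This quotient is the crossover concentration, the L at which the two routes run equally, and L over it is a selectivity factor.

**Powers of ten.** In logarithms the split becomes a straight line, since its logarithm climbs by one for each power of ten in L. Thursday's charge of 25.0 mM stands 0.385 below the crossover, and Tuesday's charge of 400 mM stands 0.819 above it. At these charges the X + L route is thus favoured on Thursday's and the route to Z on Tuesday's.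

**Tuesday's end.** The split counts for the yield once X has time to react. In Tuesday's flask the lifetime of X under both routes at the charged L, one over their summed rate, is 0.362 s, far shorter than the 16.9 s lifetime of L against the decay to D. The pairing of X runs far slower than these routes. The X charged can take up at most 40.0 mM of L, less than Tuesday's charge, so in Tuesday's flask L should stay near its charge while X goes, a pseudo-first-order case, and X.L should take one part in one plus the selectivity factor, 13.2% of the X charged.

**Thursday's end.** In Thursday's flask the half-life of X by the X.L route alone, with L as charged, is 30 s, longer than the 10 s run, and L has a half-life of 12 s by the decay to D alone. The run is thus short for X in Thursday's flask, so more L should give more X.L there. This reckoning commits to a row that rises, then falls, and it gives no figure for the middle flasks.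

**The forecast.** The forecast gave 13.3%, 22%, 30%, 26% and 14%, a row that rises, then falls, holding that at high L “the L-squared route to Z takes most of it”.

**The result.** The simulation gives 13.0%, 22.2%, 30.7%, 26.0% and 14.0%, a row that rises, then falls, with Tuesday's against the reckoned 13.2%. Tuesday's flask ends with 0% of its X free and 85.7% as Z, so Z per X.L reads 6.12, against 6.59 from the charge over the crossover. Wednesday's flask reads 1.22, which the crossover turns into an L of 73.9 mM, between the 41.4 mM left at the end and the 100 mM charged.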